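**Retrosynthetic overview**
- The target is a depsidone. Ring A (methoxy, methyl, hydroxy) and ring B (fully substituted) are joined by an ether oxygen and an ester into the seven-membered ring C, and ring B carries a five-membered lactol (hydroxyphthalide) ring D.
- Feature used: the lactol carbon of ring D sits on the ring B carbon between the carbon bearing the lactone carbonyl and the carbon bearing the diaryl ether oxygen. In a depsidone acid lacking that carbon, this is the only C–H ortho to the carboxyl group.
- Disconnections: (R)-lactol ⇐ separable mixed acetal with (S)-1-phenylethanol ⇐ racemic lactol ⇐ ozonolysis of an isocoumarin (one carbon cut out) ⇐ depsidone acid 15 + vinylene carbonate 16 by carboxylate-directed C–H annulation.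
- Acid 15 ⇐ lactonisation of a diaryl ether seco acid ⇐ Ullmann coupling of ring A phenol 5 with ring B iodide 10.
- Ring order: rings A and B come from arenes 1 and 6; ring C by lactonisation (step 11); a temporary pyranone ring by annulation (step 13); ring D by ring contraction (step 14).

Key step: step 13

Remark (assumption): lactols of this type can epimerise by ring–chain tautomerism with the open formyl acid. The lactol carbon is therefore kept as a configurationally fixed mixed acetal until the last step, and the free (R)-lactol is assumed to hold its configuration when isolated cold from a neutral, aprotic medium.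

Locants for the depsidones follow 11H-dibenzo[b,e][1,4]dioxepin-11-one: ring A C-1 to C-4, ether O-5, ring B C-6 to C-9, ester O-10, carbonyl C-11.

**Ring A phenol**

Step 1
Reactants: 1 3,4,5-trimethoxytoluene
Product: 3 2,3,4-trimethoxy-6-methylbenzaldehyde, via iminium salt 2 (not isolated)
Conditions: POCl3, DMF, 0 → 80 °C; aq. NaOAc
Reagents that add atoms: N,N-dimethylformamide, CN(C)C=O; water, O
Why: Vilsmeier–Haack formylation; the two free ring positions of 1 are equivalent and each is activated by an ortho and a para methoxy group, so one aldehyde should result after hydrolysis of the iminium salt.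

Step 2
Reactants: 3 2,3,4-trimethoxy-6-methylbenzaldehyde
Product: 4 2,3-dihydroxy-4-methoxy-6-methylbenzaldehyde
Conditions: BCl3 (3 equiv), CH2Cl2, 0 → 23 °C; H2O
Reagents that add atoms: none
Why: Chelation-directed Lewis acid cleavage of aryl methyl ethers: boron bound to the aldehyde oxygen removes the ortho methyl group and, once held on that oxygen, the neighbouring one, while the 4-methoxy group, which cannot join a chelate and is deactivated as a vinylogous ester, should stay.

Step 3
Reactants: 4 2,3-dihydroxy-4-methoxy-6-methylbenzaldehyde
Product: 5 3-(benzyloxy)-2-hydroxy-4-methoxy-6-methylbenzaldehyde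
Conditions: NaH (2.2 equiv), DMSO, 23 °C; BnBr (1.0 equiv); aq. HCl
Reagents that add atoms: benzyl bromide, BrCc1ccccc1
Why: Williamson etherification of the dianion: the 2-phenoxide is delocalised into the aldehyde and held by sodium, so the more basic 3-phenoxide should take the single equivalent of benzyl bromide.

**Ring B iodide**

Step 4
Reactants: 6 2,4-dihydroxy-3-methylbenzoic acid
Product: 7 tert-butyl 2,4-dihydroxy-3-methylbenzoate
Conditions: Me2NCH(Ot-Bu)2, toluene, 80 °C
Reagents that add atoms: N,N-dimethylformamide di-tert-butyl acetal, CN(C)C(OC(C)(C)C)OC(C)(C)C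
Why: Esterification with an amide acetal: the acid protonates the reagent and the resulting carboxylate is tert-butylated, while the much less acidic phenols are left free and no strong acid is needed.

Step 5
Reactants: 7 tert-butyl 2,4-dihydroxy-3-methylbenzoate
Product: 8 tert-butyl 2,4-dihydroxy-5-iodo-3-methylbenzoate
Conditions: NIS, MeCN, 0 → 23 °C
Reagents that add atoms: N-iodosuccinimide, O=C1CCC(=O)N1I
Why: Electrophilic aromatic iodination; C-5 is ortho to the 4-hydroxyl and para to the 2-hydroxyl and is the only activated free position, C-6 being meta to both.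

Step 6
Reactants: 8 tert-butyl 2,4-dihydroxy-5-iodo-3-methylbenzoate
Product: 9 tert-butyl 2-hydroxy-5-iodo-3-methyl-4-(prop-2-enyloxy)benzoate
Conditions: allyl bromide (1.1 equiv), K2CO3, acetone, 50 °C
Reagents that add atoms: allyl bromide, C=CCBr
Why: Williamson etherification; the 4-hydroxyl, para to the ester and next to iodine, is the more acidic and is not hydrogen-bonded, whereas the 2-hydroxyl is tied to the ester carbonyl, so one allyl group should go to O-4.

Step 7
Reactants: 9 tert-butyl 2-hydroxy-5-iodo-3-methyl-4-(prop-2-enyloxy)benzoate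
Product: 10 tert-butyl 2-(benzyloxy)-5-iodo-3-methyl-4-(prop-2-enyloxy)benzoate
Conditions: BnBr, K2CO3, DMF, 70 °C
Reagents that add atoms: benzyl bromide, BrCc1ccccc1
Why: Williamson etherification of the remaining hydrogen-bonded salicylate hydroxyl under warmer conditions; the tert-butyl ester, allyl ether and aryl iodide are stable to carbonate.

**Depsidone acid**

Step 8
Reactants: 5 3-(benzyloxy)-2-hydroxy-4-methoxy-6-methylbenzaldehyde; 10 tert-butyl 2-(benzyloxy)-5-iodo-3-methyl-4-(prop-2-enyloxy)benzoate
Product: 11 tert-butyl 2-(benzyloxy)-5-[2-(benzyloxy)-6-formyl-3-methoxy-5-methylphenoxy]-3-methyl-4-(prop-2-enyloxy)benzoate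
Conditions: CuI (20 mol%), picolinic acid (40 mol%), K3PO4, DMSO, 90 °C
Reagents that add atoms: none
Why: Ullmann diaryl ether synthesis (copper-catalysed C–O coupling); picolinic acid as ligand suits ortho-substituted phenols, the aryl iodide carries only one ortho substituent, and the aldehyde, tert-butyl ester, allyl ether and benzyl ethers tolerate phosphate base.

Step 9
Reactants: 11 diaryl ether aldehyde
Product: 12 3-(benzyloxy)-2-[4-(benzyloxy)-5-(tert-butoxycarbonyl)-3-methyl-2-(prop-2-enyloxy)phenoxy]-4-methoxy-6-methylbenzoic acid
Conditions: NaClO2, NaH2PO4, 2-methyl-2-butene, t-BuOH/THF/H2O, 23 °C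
Reagents that add atoms: sodium chlorite, [Na+].[O-]Cl=O
Why: Pinnick oxidation of the aromatic aldehyde to the acid; 2-methyl-2-butene traps hypochlorous acid so that the allyl ether and the electron-rich rings are not chlorinated.

Step 10
Reactants: 12 diaryl ether acid
Product: 13 3-(benzyloxy)-2-[4-(benzyloxy)-5-(tert-butoxycarbonyl)-2-hydroxy-3-methylphenoxy]-4-methoxy-6-methylbenzoic acid
Conditions: Pd(PPh3)4 (5 mol%), morpholine, THF, 23 °C
Reagents that add atoms: none
Why: Tsuji–Trost deallylation: zerovalent palladium ionises the allyl aryl ether and morpholine takes the allyl group, leaving the benzyl ethers and the tert-butyl ester.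

Step 11
Reactants: 13 hydroxy acid (seco acid)
Product: 14 tert-butyl 4,8-bis(benzyloxy)-3-methoxy-1,9-dimethyl-11-oxo-11H-dibenzo[b,e][1,4]dioxepine-7-carboxylate
Conditions: DCC, DMAP (cat.), CH2Cl2, 0 → 23 °C
Reagents that add atoms: none
Why: Steglich-type carbodiimide lactonisation; the activated ring A acid is held next to the ring B phenol by the diaryl ether, so the seven-membered ring C should close faster than intermolecular esterification, and the ring B carboxyl is masked as its tert-butyl ester.

Step 12
Reactants: 14 depsidone tert-butyl ester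
Product: 15 4,8-bis(benzyloxy)-3-methoxy-1,9-dimethyl-11-oxo-11H-dibenzo[b,e][1,4]dioxepine-7-carboxylic acid
Conditions: TFA/CH2Cl2 (1:4), 0 → 23 °C
Reagents that add atoms: none
Why: Acidolysis of the tert-butyl ester by loss of the tert-butyl cation; the aryl ester of ring C and the aryl benzyl ethers are stable to trifluoroacetic acid at this temperature.

**Key annulation and ring contraction**

Step 13
Reactants: 15 depsidone acid; 16 vinylene carbonate
Product: 17 depsidone-fused isocoumarin (C-6 and the C-7 carboxyl of 15 bridged by CH=CH–O; 3,4-unsubstituted pyranone ring)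
Conditions: [Cp*RhCl2]2 (5 mol%), AgSbF6 (20 mol%), NaOAc (30 mol%), vinylene carbonate (3 equiv), 1,2-dichloroethane, 100 °C, sealed tube
Reagents that add atoms: none
Why: The carboxylate of 15 binds cationic Cp*Rh (trivalent rhodium), and acetate-assisted concerted metalation–deprotonation at C-6, the only C–H ortho to the carboxyl group, gives a five-membered rhodacycle. Vinylene carbonate 16 inserts into the Rh–aryl bond to a seven-membered rhodacycle, the carboxylate oxygen then bonds to the rhodium-bearing carbon, and the carbonate bridge is expelled as CO2 and water, which forms the C3=C4 double bond and returns trivalent rhodium without an external oxidant. The closest known reaction type is the trivalent rhodium catalysed C–H/O–H annulation of benzoic acids with vinylene carbonate or alkynes to isocoumarins. The pyranone ring is closed as a formal [4+2] annulation, the C–C bond first by migratory insertion and the six-membered ring then by C–O bond formation at the former alkene carbon. No stereocentre is formed. The step needs site selectivity and chemoselectivity: the other ortho position of the carboxyl group carries the benzyloxy group, ring A has no directing group next to its single C–H, and the aryl ester of ring C and the benzyl ethers are inert to the acetate-buffered conditions.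

Step 14
Reactants: 17 depsidone-fused isocoumarin
Product: 20 racemic depsidone lactol (C-6 bears CH(OH) joined through oxygen to the C-7 carbonyl; both phenols as benzyl ethers), via ozonide 18 (not isolated), via formyl anhydride aldehyde 19 (not isolated)
Conditions: O3, CH2Cl2, −78 °C (Sudan Red 7B end point); Me2S, −78 → 23 °C; THF/pH 7 phosphate buffer, 0 → 23 °C
Reagents that add atoms: ozone, [O-][O+]=O
Why: Ozonolysis: the enol ester double bond of the pyranone is far more reactive towards ozone than the alkoxyarenes, reduction of the ozonide leaves an aldehyde on C-6 and a mixed formic anhydride on C-7, the buffer hydrolyses the anhydride at the formyl carbon, and the formyl acid closes to the five-membered lactol, which forms as the racemate.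

**Resolution and deprotection**

Step 15
Reactants: 20 racemic depsidone lactol; 21 (S)-1-phenylethanol
Product: 22 mixed acetal of 20 in which the lactol OH is replaced by (S)-1-phenylethoxy and the acetal carbon is (R)
Conditions: (S)-1-phenylethanol (3 equiv), CSA (5 mol%), 4 Å MS, CH2Cl2, 23 °C; separation of the two acetal epimers on silica gel
Reagents that add atoms: none
Why: Acid-catalysed acetalisation of the lactol (pseudoester formation, akin to a Fischer glycosidation): the alcohol C–O bond is not broken so its (S) centre is kept, the acetal carbon forms as both epimers, which are diastereomers and should be separable, the (R)-acetal is taken on after assignment by crystallography, and the other epimer can be returned to the same acid conditions for equilibration.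

Step 16
Reactants: 22 (R)-acetal
Product: 23 target, the (R)-lactol with both phenols free
Conditions: H2 (1 atm), Pd(OH)2/C, EtOAc, 23 °C
Reagents that add atoms: none
Why: Catalytic hydrogenolysis cleaves three benzylic O–C bonds on the benzyl side (two aryl benzyl ethers and the O–CH(CH3)Ph bond of the acetal), so no bond to the lactol carbon is broken and its (R) configuration is carried over from 22, and the neutral aprotic medium avoids ring–chain epimerisation.

**Compound list**

1 | 3,4,5-trimethoxytoluene | Cc1cc(OC)c(OC)c(OC)c1 | starting material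
2 | N-[(2,3,4-trimethoxy-6-methylphenyl)methylidene]-N-methylmethanaminium dichlorophosphate | COc1cc(C)c(C=[N+](C)C)c(OC)c1OC.[O-]P(=O)(Cl)Cl | intermediate
3 | 2,3,4-trimethoxy-6-methylbenzaldehyde | COc1cc(C)c(C=O)c(OC)c1OC | intermediate
4 | 2,3-dihydroxy-4-methoxy-6-methylbenzaldehyde | COc1cc(C)c(C=O)c(O)c1O | intermediate
5 | 3-(benzyloxy)-2-hydroxy-4-methoxy-6-methylbenzaldehyde | COc1cc(C)c(C=O)c(O)c1OCc1ccccc1 | intermediate
6 | 2,4-dihydroxy-3-methylbenzoic acid | Cc1c(O)ccc(C(=O)O)c1O | starting material
7 | tert-butyl 2,4-dihydroxy-3-methylbenzoate | Cc1c(O)ccc(C(=O)OC(C)(C)C)c1O | intermediate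
8 | tert-butyl 2,4-dihydroxy-5-iodo-3-methylbenzoate | Cc1c(O)c(I)cc(C(=O)OC(C)(C)C)c1O | intermediate
9 | tert-butyl 2-hydroxy-5-iodo-3-methyl-4-(prop-2-enyloxy)benzoate | Cc1c(OCC=C)c(I)cc(C(=O)OC(C)(C)C)c1O | intermediate
10 | tert-butyl 2-(benzyloxy)-5-iodo-3-methyl-4-(prop-2-enyloxy)benzoate | Cc1c(OCC=C)c(I)cc(C(=O)OC(C)(C)C)c1OCc1ccccc1 | intermediate
11 | tert-butyl 2-(benzyloxy)-5-[2-(benzyloxy)-6-formyl-3-methoxy-5-methylphenoxy]-3-methyl-4-(prop-2-enyloxy)benzoate | COc1cc(C)c(C=O)c(Oc2cc(C(=O)OC(C)(C)C)c(OCc3ccccc3)c(C)c2OCC=C)c1OCc1ccccc1 | intermediate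
12 | 3-(benzyloxy)-2-[4-(benzyloxy)-5-(tert-butoxycarbonyl)-3-methyl-2-(prop-2-enyloxy)phenoxy]-4-methoxy-6-methylbenzoic acid | COc1cc(C)c(C(=O)O)c(Oc2cc(C(=O)OC(C)(C)C)c(OCc3ccccc3)c(C)c2OCC=C)c1OCc1ccccc1 | intermediate
13 | 3-(benzyloxy)-2-[4-(benzyloxy)-5-(tert-butoxycarbonyl)-2-hydroxy-3-methylphenoxy]-4-methoxy-6-methylbenzoic acid | COc1cc(C)c(C(=O)O)c(Oc2cc(C(=O)OC(C)(C)C)c(OCc3ccccc3)c(C)c2O)c1OCc1ccccc1 | intermediate
14 | tert-butyl 4,8-bis(benzyloxy)-3-methoxy-1,9-dimethyl-11-oxo-11H-dibenzo[b,e][1,4]dioxepine-7-carboxylate | COc1cc(C)c2c(c1OCc4ccccc4)Oc3c(c(C)c(OCc5ccccc5)c(C(=O)OC(C)(C)C)c3)OC2=O | intermediate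
15 | 4,8-bis(benzyloxy)-3-methoxy-1,9-dimethyl-11-oxo-11H-dibenzo[b,e][1,4]dioxepine-7-carboxylic acid | COc1cc(C)c2c(c1OCc4ccccc4)Oc3c(c(C)c(OCc5ccccc5)c(C(=O)O)c3)OC2=O | intermediate
16 | vinylene carbonate | O=C1OC=CO1 | starting material
17 | depsidone-fused isocoumarin (C-6 and the C-7 carboxyl of 15 bridged by CH=CH–O) | COc1cc(C)c2c(c1OCc4ccccc4)Oc3c(c(C)c(OCc5ccccc5)c6c3C=COC6=O)OC2=O | intermediate
18 | secondary ozonide of 17 (1,2,4-trioxolane across the former C3=C4 bond, racemic) | COc1cc(C)c2c(c1OCc4ccccc4)Oc3c(c(C)c(OCc5ccccc5)c6c3C7OOC(O7)OC6=O)OC2=O | intermediate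
19 | depsidone with a formyl group on C-6 and a carboxylic formic anhydride on C-7 | COc1cc(C)c2c(c1OCc4ccccc4)Oc3c(c(C)c(OCc5ccccc5)c(C(=O)OC=O)c3C=O)OC2=O | intermediate
20 | racemic depsidone lactol, both phenols as benzyl ethers | COc1cc(C)c2c(c1OCc4ccccc4)Oc1c(c(C)c(OCc5ccccc5)c3c1C(O)OC3=O)OC2=O | intermediate
21 | (S)-1-phenylethanol | C[C@H](O)c1ccccc1 | starting material
22 | mixed acetal of 20 with (S)-1-phenylethanol, acetal carbon (R) | COc1cc(C)c2c(c1OCc4ccccc4)Oc1c(c(C)c(OCc5ccccc5)c3c1[C@H](O[C@@H](C)c6ccccc6)OC3=O)OC2=O | intermediate
23 | target, (R)-lactol depsidone | COc1cc(C)c2c(c1O)Oc1c(c(C)c(O)c3c1[C@H](O)OC3=O)OC2=O | target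

**Step count**

Total: 16 steps. Longest linear sequence: 13 steps (from 6 through steps 4–7 and 8–16).

**Steps most likely to fail**

Step 13. Metalation at C-6 may be slow because this C–H is flanked by the carboxylate and the bulky aryloxy group, so that vinylene carbonate decomposes or the acid loses CO2 before annulation occurs. The fallback replaces C–H annulation by directed metalation and sets out from ester 14. TMPMgCl·LiCl in THF at −20 °C should magnesiate the same C–H, which lies between the ester and the aryloxy oxygen, to give the arylmagnesium chloride F1 (not isolated). DMF then gives the formyl ester F2. TFA in CH2Cl2 cleaves the tert-butyl ester and the formyl acid closes to lactol 20, where the route is rejoined.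

Step 8. The hydrogen-bonded, chelating salicylaldehyde phenoxide may bind copper and couple slowly, so that protodeiodination of 10 and decomposition of the aldehyde take over. The fallback is a metal-free arylation with a diaryliodonium salt and sets out from iodide 10. mCPBA and TsOH·H2O in CH2Cl2/CF3CH2OH at 23 °C, followed by 1,3,5-trimethoxybenzene, should give the aryl(2,4,6-trimethoxyphenyl)iodonium tosylate F3. The potassium phenoxide of 5 (t-BuOK, THF, 23–40 °C) should take up the ring B aryl group by ligand coupling on trivalent iodine, the trimethoxyphenyl group staying on iodine, and give 11, where the route is rejoined.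

Step 16. Over-reduction at the benzylic lactol carbon, slow cleavage of the hindered 1-phenylethyl acetal, or loss of configuration by ring opening of the freed lactol on the catalyst may occur. The fallback uses no reductant and resolves at the very end; it sets out from racemic lactol 20. BCl3 with pentamethylbenzene in CH2Cl2 at −78 °C should remove both benzyl ethers without touching the methyl ether and give the racemic depsidone lactol F4. This is separated into its enantiomers by preparative supercritical fluid chromatography on an amylose tris(3,5-dimethylphenylcarbamate) phase with CO2/2-propanol and no additive; the (R)-enantiomer is 23.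

**Further compounds**

F1 | step 13 | arylmagnesium chloride of 14, magnesium on C-6 | COc1cc(C)c2c(c1OCc4ccccc4)Oc3c(c(C)c(OCc5ccccc5)c(C(=O)OC(C)(C)C)c3[Mg]Cl)OC2=O
F2 | step 13 | tert-butyl 4,8-bis(benzyloxy)-6-formyl-3-methoxy-1,9-dimethyl-11-oxo-11H-dibenzo[b,e][1,4]dioxepine-7-carboxylate | COc1cc(C)c2c(c1OCc4ccccc4)Oc3c(c(C)c(OCc5ccccc5)c(C(=O)OC(C)(C)C)c3C=O)OC2=O
F3 | step 8 | [4-(benzyloxy)-5-(tert-butoxycarbonyl)-3-methyl-2-(prop-2-enyloxy)phenyl](2,4,6-trimethoxyphenyl)iodonium 4-methylbenzenesulfonate | Cc1c(OCC=C)c([I+]c2c(OC)cc(OC)cc2OC)cc(C(=O)OC(C)(C)C)c1OCc1ccccc1.[O-]S(=O)(=O)c1ccc(C)cc1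
F4 | step 16 | racemic depsidone lactol with both phenols free | COc1cc(C)c2c(c1O)Oc1c(c(C)c(O)c3c1C(O)OC3=O)OC2=O
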